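**Retrosynthetic overview**
1. Target ⇐ its 5'-O-isopropyl ether (last step: BCl3 dealkylation).
2. M axis, 2'-CH3 and 8-OH ⇐ one new step: nickel-catalysed atroposelective reductive opening of the benzylic C–O bond of a configurationally labile O8–CH2–C2' (pyran) bridged biaryl.
3. Bridged biaryl ⇐ intramolecular palladium direct arylation (C7–C1' bond, pyran ring) of a naphthylmethyl isoquinolinyl ether ⇐ Mitsunobu union of the two fragments.
4. 1,3-Dimethylisoquinolin-8-ol ⇐ pyridine ring by NH3 annulation of an ortho-alkynyl acetophenone ⇐ 2',6'-dihydroxyacetophenone (monotriflate, Sonogashira with propyne).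
5. Bromonaphthylmethanol ⇐ second naphthalene ring by Stobbe condensation/Friedel–Crafts closure on bromine-blocked 2-bromo-5-hydroxybenzaldehyde; ring order: isoquinoline and naphthalene rings separately, pyran ring last and opened again.

Assumption: the SMILES is taken as the constitution (4'-OMe, free 5'-OH); its only stereogenic unit is the C7–C1' biaryl axis, which a SMILES string cannot encode, and for the ent series it is taken as M (seen along the axis, the shorter turn from C8a' to C8 is counter-clockwise), so the names carry the descriptor and the SMILES do not.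

**Step 1**
Reactants: 1 2',6'-dihydroxyacetophenone
Product: 2 2-acetyl-3-hydroxyphenyl trifluoromethanesulfonate
Conditions: Tf2O (1.05 equiv), pyridine, CH2Cl2, −20 to 0 °C
Reagents that add atoms: triflic anhydride, O=S(=O)(OS(=O)(=O)C(F)(F)F)C(F)(F)F
Why: O-sulfonylation of a phenol stops at the monotriflate because the remaining hydroxyl is locked in a hydrogen bond to the acetyl carbonyl and is deactivated.

**Step 2**
Reactants: 2 2-acetyl-3-hydroxyphenyl trifluoromethanesulfonate; 3 propyne
Product: 4 1-[2-hydroxy-6-(prop-1-yn-1-yl)phenyl]ethan-1-one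
Conditions: Pd(PPh3)2Cl2 (3 mol %), CuI (6 mol %), Et3N, DMF, 50 °C, sealed
Reagents that add atoms: none
Why: Sonogashira coupling, in which the triflate ortho to the acetyl group adds readily to zerovalent palladium and the copper acetylide of propyne transmetalates.

**Step 3**
Reactants: 4 1-[2-hydroxy-6-(prop-1-yn-1-yl)phenyl]ethan-1-one
Product: 6 1,3-dimethylisoquinolin-8-ol, via N–H ketimine 5 (not isolated)
Conditions: NH3 (7 M in MeOH), sealed tube, 90 °C
Reagents that add atoms: ammonia, N
Why: Condensation to the hydrogen-bond-stabilised ketimine followed by 6-endo-dig hydroamination of the alkyne (aza-annulation of an ortho-alkynyl aryl ketone) gives the aromatic pyridine ring.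

**Step 4**
Reactants: 7 2-bromo-5-hydroxybenzaldehyde
Product: 8 2-bromo-5-isopropoxybenzaldehyde
Conditions: 2-bromopropane, K2CO3, DMF, 60 °C
Reagents that add atoms: 2-bromopropane, CC(C)Br
Why: Williamson ether synthesis installs the isopropyl group that will later be removed selectively beside the methyl ether.

**Step 5**
Reactants: 8 2-bromo-5-isopropoxybenzaldehyde; 9 diethyl succinate
Product: 10 (E)-4-(2-bromo-5-isopropoxyphenyl)-3-(ethoxycarbonyl)but-3-enoic acid
Conditions: KOtBu, t-BuOH, reflux; then aq. HCl
Reagents that add atoms: none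
Why: Stobbe condensation gives the half-ester mainly as the E isomer, which holds the aryl group cis to the CH2CO2H arm as needed for ring closure.

**Step 6**
Reactants: 10 (E)-4-(2-bromo-5-isopropoxyphenyl)-3-(ethoxycarbonyl)but-3-enoic acid
Product: 11 ethyl 4-acetoxy-8-bromo-5-isopropoxy-2-naphthoate
Conditions: Ac2O, NaOAc, 140 °C
Reagents that add atoms: acetic anhydride, CC(=O)OC(C)=O
Why: Intramolecular Friedel–Crafts acylation via the mixed anhydride and enol acetylation (Stobbe naphthalene synthesis); the bromine blocks the ortho position para to the isopropoxy group, so closure must occur ortho to it and the two oxygens end up peri (C4/C5).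

**Step 7**
Reactants: 11 ethyl 4-acetoxy-8-bromo-5-isopropoxy-2-naphthoate
Product: 13 ethyl 4-hydroxy-5-isopropoxy-2-naphthoate, via bromonaphthol 12 (not isolated)
Conditions: K2CO3, EtOH, 20 °C; then H2 (1 atm), Pd/C, 20 °C
Reagents that add atoms: none
Why: Base-mediated transesterification frees the naphthol and palladium-catalysed hydrodehalogenation removes the blocking bromine, while the ethyl ester is unchanged in ethanol.

**Step 8**
Reactants: 13 ethyl 4-hydroxy-5-isopropoxy-2-naphthoate
Product: 14 ethyl 1-bromo-4-hydroxy-5-isopropoxy-2-naphthoate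
Conditions: NBS (1.0 equiv), MeCN, −20 °C
Reagents that add atoms: N-bromosuccinimide, O=C1CCC(=O)N1Br
Why: Electrophilic aromatic bromination goes para to the free naphthol hydroxyl (the α position C1), since a free OH activates more strongly than the isopropyl ether in the other ring and the ortho site C3 is a less reactive β position squeezed between OH and ester.

**Step 9**
Reactants: 14 ethyl 1-bromo-4-hydroxy-5-isopropoxy-2-naphthoate
Product: 15 ethyl 1-bromo-5-isopropoxy-4-methoxy-2-naphthoate
Conditions: MeI, K2CO3, DMF, 40 °C
Reagents that add atoms: iodomethane, CI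
Why: Williamson O-methylation of the only free hydroxyl fixes the 4-OMe/5-O-isopropyl differentiation.

**Step 10**
Reactants: 15 ethyl 1-bromo-5-isopropoxy-4-methoxy-2-naphthoate
Product: 16 (1-bromo-5-isopropoxy-4-methoxynaphthalen-2-yl)methanol
Conditions: i-Bu2AlH (2.5 equiv), CH2Cl2, −78 to 0 °C; aq. KNaC4H4O6
Reagents that add atoms: none
Why: Hydride reduction of the ester to the primary alcohol leaves the aryl bromide and both ethers untouched.

**Step 11**
Reactants: 16 (1-bromo-5-isopropoxy-4-methoxynaphthalen-2-yl)methanol; 6 1,3-dimethylisoquinolin-8-ol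
Product: 17 8-[(1-bromo-5-isopropoxy-4-methoxynaphthalen-2-yl)methoxy]-1,3-dimethylisoquinoline
Conditions: PPh3, DIAD, THF, 0 to 20 °C
Reagents that add atoms: none
Why: Mitsunobu etherification of a primary benzylic alcohol with an acidic phenol; the ring nitrogen is flanked by two methyl groups and does not compete.

**Step 12**
Reactants: 17 8-[(1-bromo-5-isopropoxy-4-methoxynaphthalen-2-yl)methoxy]-1,3-dimethylisoquinoline
Product: 18 pyran-bridged biaryl (C7–C1' bond formed; six-membered ring O8–CH2–C2'–C1'–C7–C8)
Conditions: Pd(OAc)2 (10 mol %), PCy3·HBF4 (20 mol %), K2CO3, PivOH (30 mol %), DMA, 110 °C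
Reagents that add atoms: none
Why: Intramolecular palladium-catalysed direct arylation (oxidative addition of zerovalent palladium into C1'–Br, then concerted metalation–deprotonation at C7, the only free position ortho to the ether oxygen) closes the six-membered ring; the bridged biaryl has no fixed stereo element because its helix inverts fast.

**Step 13**
Reactants: 18 pyran-bridged biaryl; 19 triethylsilane
Product: 21 (M)-7-(5-isopropoxy-4-methoxy-2-methylnaphthalen-1-yl)-1,3-dimethylisoquinolin-8-ol, via triethylsilyl ether 20 (not isolated)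
Conditions: Ni(cod)2 (10 mol %), chiral NHC L* (12 mol %), Et3SiH (1.5 equiv), toluene, 25 °C; then K2CO3 (cat.), MeOH, 0 °C
Reagents that add atoms: none
Why: Proposed new method: zerovalent nickel carrying the bulky chiral carbene L* (a C2-symmetric IPr-type NHC whose four isopropyl groups are replaced by 1-phenylethyl groups; the antipode that gives M is picked in a first small run) inserts into the benzylic C–O bond of 18 to give an η3-naphthylmethyl divalent nickel aryloxide, Si–H/Ni–O σ-bond metathesis with Et3SiH gives the silyl ether and a benzyl nickel hydride, and C–H reductive elimination creates the 2'-methyl group; since the two helical forms of 18 interconvert fast while the ring-opened tri-ortho-substituted biaryl cannot rotate at 25 °C, the catalyst turns all material into one atropisomer (dynamic kinetic resolution, M axis set here), the closest known reaction types being nickel-catalysed reductive cleavage and stereospecific cross-coupling of naphthylmethyl ethers and the atroposelective hydride opening of configurationally labile biaryl lactones.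

**Step 14**
Reactants: 21 (M)-7-(5-isopropoxy-4-methoxy-2-methylnaphthalen-1-yl)-1,3-dimethylisoquinolin-8-ol
Product: 22 (M)-7-(5-hydroxy-4-methoxy-2-methylnaphthalen-1-yl)-1,3-dimethylisoquinolin-8-ol
Conditions: BCl3 (5 equiv), CH2Cl2, −78 to 0 °C; then H2O
Reagents that add atoms: none
Why: Lewis-acid ether cleavage removes the secondary isopropyl group much faster than the methyl group, and at 0 °C or below the axis does not rotate.

**Compound list**
1 | 2',6'-dihydroxyacetophenone | CC(=O)c1c(O)cccc1O | starting material
2 | 2-acetyl-3-hydroxyphenyl trifluoromethanesulfonate | CC(=O)c1c(O)cccc1OS(=O)(=O)C(F)(F)F | intermediate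
3 | propyne | CC#C | starting material
4 | 1-[2-hydroxy-6-(prop-1-yn-1-yl)phenyl]ethan-1-one | CC#Cc1cccc(O)c1C(C)=O | intermediate
5 | 2-(1-iminoethyl)-3-(prop-1-yn-1-yl)phenol (N–H ketimine) | CC#Cc1cccc(O)c1C(C)=N | intermediate
6 | 1,3-dimethylisoquinolin-8-ol | Cc1cc2cccc(O)c2c(C)n1 | intermediate
7 | 2-bromo-5-hydroxybenzaldehyde | O=Cc1cc(O)ccc1Br | starting material
8 | 2-bromo-5-isopropoxybenzaldehyde | CC(C)Oc1ccc(Br)c(C=O)c1 | intermediate
9 | diethyl succinate | CCOC(=O)CCC(=O)OCC | starting material
10 | (E)-4-(2-bromo-5-isopropoxyphenyl)-3-(ethoxycarbonyl)but-3-enoic acid | CCOC(=O)/C(CC(=O)O)=C/c1cc(OC(C)C)ccc1Br | intermediate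
11 | ethyl 4-acetoxy-8-bromo-5-isopropoxy-2-naphthoate | CCOC(=O)c1cc(OC(C)=O)c2c(OC(C)C)ccc(Br)c2c1 | intermediate
12 | ethyl 8-bromo-4-hydroxy-5-isopropoxy-2-naphthoate | CCOC(=O)c1cc(O)c2c(OC(C)C)ccc(Br)c2c1 | intermediate
13 | ethyl 4-hydroxy-5-isopropoxy-2-naphthoate | CCOC(=O)c1cc(O)c2c(OC(C)C)cccc2c1 | intermediate
14 | ethyl 1-bromo-4-hydroxy-5-isopropoxy-2-naphthoate | CCOC(=O)c1cc(O)c2c(OC(C)C)cccc2c1Br | intermediate
15 | ethyl 1-bromo-5-isopropoxy-4-methoxy-2-naphthoate | CCOC(=O)c1cc(OC)c2c(OC(C)C)cccc2c1Br | intermediate
16 | (1-bromo-5-isopropoxy-4-methoxynaphthalen-2-yl)methanol | OCc1cc(OC)c2c(OC(C)C)cccc2c1Br | intermediate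
17 | 8-[(1-bromo-5-isopropoxy-4-methoxynaphthalen-2-yl)methoxy]-1,3-dimethylisoquinoline | Cc1cc2cccc(OCc3cc(OC)c4c(OC(C)C)cccc4c3Br)c2c(C)n1 | intermediate
18 | pyran-bridged biaryl: 7-(5-isopropoxy-4-methoxynaphthalen-1-yl)-1,3-dimethylisoquinoline whose C2' carries a CH2 bonded to O8 (helix inverts fast, no fixed stereo element) | Cc1cc2ccc3-c4c(COc3c2c(C)n1)cc(OC)c1c(OC(C)C)cccc41 | intermediate
19 | triethylsilane | CC[SiH](CC)CC | starting material
20 | (M)-7-(5-isopropoxy-4-methoxy-2-methylnaphthalen-1-yl)-1,3-dimethyl-8-(triethylsilyloxy)isoquinoline | Cc1cc2ccc(-c3c(C)cc(OC)c4c(OC(C)C)cccc34)c(O[Si](CC)(CC)CC)c2c(C)n1 | intermediate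
21 | (M)-7-(5-isopropoxy-4-methoxy-2-methylnaphthalen-1-yl)-1,3-dimethylisoquinolin-8-ol | Cc1cc2ccc(-c3c(C)cc(OC)c4c(OC(C)C)cccc34)c(O)c2c(C)n1 | intermediate
22 | (M)-7-(5-hydroxy-4-methoxy-2-methylnaphthalen-1-yl)-1,3-dimethylisoquinolin-8-ol | COc1cc(C)c(-c2ccc3cc(C)nc(C)c3c2O)c2cccc(O)c12 | target

**Totals and risks**
Total step count: 14. Longest linear sequence: 11 (steps 4 to 14; the isoquinoline branch, steps 1 to 3, joins at step 11).

Most likely to fail:

Step 13 (the proposed nickel ring opening; turnover and the sense and level of atroposelection are untested). The fallback uses the known lactone method; it sets out from 18 and comes back at 21. Oxidation of the O–CH2 group with pyridinium chlorochromate [C5H5NH][CrO3Cl] (CH2Cl2, reflux) gives the configurationally labile biaryl lactone F1. Its atroposelective reductive ring opening with BH3·THF and an oxazaborolidine (CBS) catalyst of the appropriate antipode (THF, 0 °C) gives hydroxymethyl phenol F2, which has the spatial arrangement of M-21 but is formally P because the CH2OH group raises the CIP rank of C2'. Appel bromination (PPh3, CBr4, CH2Cl2, 0 °C) gives bromomethyl phenol F3, which is hydrogenolysed at once (H2, Pd/C, NaOAc, EtOAc, 20 °C) to 21. Any F3 that closes back to 18 costs yield only, not enantiomeric purity.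

Step 12 (hindered bromide, a helically strained product, and a basic heterocycle that may slow the palladium catalyst). The fallback sets out from 17 and comes back at 18. It replaces the palladium C–H activation by a radical ring closure: the C1' aryl radical (Bu3SnH, AIBN, toluene, 100 °C) attacks C7 in a homolytic aromatic substitution and rearomatises, and no further compound arises (none F0).

Step 3 (ketimine formation on a di-ortho-substituted, hydrogen-bonded ketone and 6-endo versus 5-exo closure). The fallback sets out from 4 and comes back at 6. Carbonyl-assisted hydration of the alkyne (TfOH cat., H2O, CF3CH2OH, 50 °C) gives 1,5-diketone F4, and the classical condensation of a 1,5-diketone with ammonia (NH4OAc, AcOH, 80 °C) closes the pyridine ring to 6.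

**Further compounds**
F1 | step 13 | biaryl lactone: analogue of 18 with C=O in place of the bridging CH2 (O8–C(=O)–C2'; helix inverts fast) | Cc1cc2ccc3-c4c(C(=O)Oc3c2c(C)n1)cc(OC)c1c(OC(C)C)cccc41
F2 | step 13 | 7-[2-(hydroxymethyl)-5-isopropoxy-4-methoxynaphthalen-1-yl]-1,3-dimethylisoquinolin-8-ol, axis formally P (same spatial arrangement as M-21) | Cc1cc2ccc(-c3c(CO)cc(OC)c4c(OC(C)C)cccc34)c(O)c2c(C)n1
F3 | step 13 | 7-[2-(bromomethyl)-5-isopropoxy-4-methoxynaphthalen-1-yl]-1,3-dimethylisoquinolin-8-ol, axis formally P (same spatial arrangement as M-21) | Cc1cc2ccc(-c3c(CBr)cc(OC)c4c(OC(C)C)cccc34)c(O)c2c(C)n1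
F0 | step 12 | none | none
F4 | step 3 | 1-[2-hydroxy-6-(2-oxopropyl)phenyl]ethan-1-one | CC(=O)Cc1cccc(O)c1C(C)=O
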